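## Structural features

The target is a pentacyclic spiro compound in which an isoindolin-1-one (benzene ring A fused to γ-lactam ring B) and a 2H-naphtho[1,8-bc]furan (furan ring C bridging the peri positions of a naphthalene made of rings D and E) share a single carbon. That carbon, C3 of the lactam, is the only stereocentre: it is quaternary, bonded to N2, to the ring C oxygen O1', to C3a of ring A and to C8' of ring D, has no neighbouring stereocentre, and is (S) by the sequence rule (O1' > N2 > C3a > C8', the methoxy-bearing aryl outranking the hydroxy-bearing one). Primed locants are those of the parent naphthalene throughout: C1' carries O1', C3' the methyl group (ring E), C7' the free hydroxyl (ring D) and C8' the spiro carbon. Ring A is contiguously trisubstituted, with methoxy on C4, the spiro carbon on C3a and the lactam carbonyl C1 on C7a, and N2 bears a 2-hydroxyethyl chain. The fragile element is the N-acyl N,O-ketal: acid can ionize it at C3 and base can open it through the C7' naphtholate as an ortho-quinone methide, either of which would erase the configuration; the electron-rich naphthol is also oxidation-prone, and the doubly benzylic C3–O and C3–N bonds exclude hydrogenolysis. The real difficulty is to assemble the crowded C3, which carries four different substituents between two ortho-oxygenated aryl groups, and to fix its absolute configuration with no other stereocentre to lean on. The key step exploits the 1,2,3-pattern of ring A: C3a and C7a are the two carbons of 3-methoxybenzyne, C1 with N2 and its side chain is an isocyanide, and C3 with O1' and rings D and E is the carbonyl group of a peri-naphtholactone.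

## Logic of the disconnections

21 from 20. The O–Si bond of the side-chain oxygen is cut. The primary hydroxyl has to stay masked from step 10 to step 12, where it would add to the aryne or to the imidate carbon C1. Nothing is gained in skeleton; the last step becomes a single deprotection. The forward step must use fluoride without forming the C7' naphtholate.

20 from 19. The C3–N2 bond is cut and replaced by a bond from C3 to the oxygen on C1, which turns the lactam into its ring-isomeric imidate. The imidate is what a three-component coupling delivers and the lactam is the more stable isomer. Their interconversion passes through a planar, cationic C3, the one point at which a chiral counter-ion can install the configuration. The stereocentre thereby disappears from every earlier intermediate. The forward step must be a kinetically controlled closure with no racemic background and no re-ionization of the product.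

19 from 18. The O–allyl bond at C7' is cut. The naphthol must be a fluoride-stable ether in step 10 but free in step 12, where it lends quinone-methide character to the cation and anchors the catalyst by a hydrogen bond. The forward step must unmask it without acid or strong base, since the imidate ketal is acid-labile.

18 from 11, 15 and 16 (through 17). Three bonds are cut: C7a–C1, C3a–C3 and O–C1. Ring A then reduces to an aryne, C1/N2 and the chain to an isocyanide, and C3 with rings C, D and E to a lactone. These are three fragments of similar size that contain every skeletal atom of the target. The forward step needs the isocyanide to attack the aryne carbon remote from methoxy, and the resulting anion to add to the lactone carbonyl before it is protonated or consumed by a second aryne.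

11 from 9 (through 10). The bond between the carbonyl carbon (future C3) and C8' is cut. The carbonyl can be delivered from the C1' oxygen to a peri carbanion through a five-membered transition state, so the strained lactone reduces to a bromonaphthyl carbonate. The forward step needs halogen–metal exchange to outrun attack on the carbonate and the allyl ether to stay inert.

9 from 8, and 8 from 7. The C8'–Br bond and then the O–C(=O) bond at C1' are cut. The carbonate deactivates its own ring so that the C7' ether directs the electrophile to C8', and it stores the future C3. The forward step needs bromination at C8' only.

7 from 5 (through 6). The ring bond C1'–C8a' is cut, opening ring E. The naphthalene reduces to a para-substituted benzene with a four-carbon acid chain that already holds the C3' methyl, so no later adjustment of oxidation level is needed. The forward step needs the alkene isomers of 5 to equilibrate under the cyclization conditions.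

5 from 2 and 3 (through 4), and 2 from 1. The C=C bond of the chain (olefination) and the O–allyl bond are cut, leading to a commercial ketophenol and a phosphonate. The forward olefination need not be selective in geometry.

15 from 14, 14 from 13, 13 from 12. The isocyanide is a dehydrated formamide; the O–Si and N–CHO bonds are then cut back to the amino alcohol. The forward sequence needs N-selective formylation and a dehydration that spares the silyl ether.

## Other disconnections considered

Alternative 1: The cut goes through ring D at C8'–C8a' and C6'–C7'. In the forward direction, light or heat expels dinitrogen from the 2-diazo-1,3-diketone A2. The ring E aryl group migrates to the carbene carbon (Wolff rearrangement), and the resulting aroyl ketene closes onto the ortho vinyl group (6π electrocyclization) and tautomerizes to the 1-aroyl-2-naphthol A1.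
- In its favour: the crowded C3–C8' bond and the full oxygen pattern of the naphthalene arrive together, with the two naphthalene oxygens already differentiated, and ring A enters intact with a bromine that could later become C1.
- Against it here: either aryl group of A2 can migrate and only one migration leads to A1. Acyl ketenes also dimerize or close through oxygen. A2 needs a hindered unsymmetrical diketone plus diazo transfer. The step forms neither C1 nor the stereocentre, so carbonylation, lactam formation and an enantioselective spiro closure would still follow.
- Comparison: structurally it spends its key step on ring D, which the chosen plan obtains by a classical benzannulation, and it is clearly longer. Mechanistically the two plans are comparably bold (migratory selectivity against three-component efficiency). It is the better plan on one point: the spiro centre would be closed from a keto amide through an N-acyl ketiminium ion, an ion pair with closer precedent in chiral phosphoric acid catalysis than the imidate ionization used here. It is the equal of the chosen plan in regiochemical certainty on ring A.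

Alternative 2: The cut goes through ring A at C3a–C4 and C7–C7a. In the forward direction, 3-methoxy-2-pyrone A4 and the naphthyl ynone ester A5 combine in a Diels–Alder reaction, and the bicyclic lactone loses CO2 to give the 2-aroyl-3-methoxybenzoate A3.
- In its favour: it is convergent, the aromatization is irreversible, and the regiochemistry is electronically matched (the nucleophilic pyrone terminus C6 pairs with the alkyne carbon β to the ketone). A3 holds C1 at the carboxyl level and C3 as a ketone, so ethanolamine could close the hydroxy lactam directly.
- Against it here: the regiochemical margin rests on the small difference between a ketone and an ester acceptor. Pyrone cycloadditions need high temperatures at which a hindered ynone may polymerize. A5 needs the same naphthalene work as 11 plus the ynone construction. Benzyl ethers call for hydrogenolysis, which threatens the doubly benzylic C3 once the spiro ketal exists. The stereocentre is again left for later.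
- Comparison: it is the better plan on protecting-group economy at nitrogen (no silyl ether, no fluoride) and on having the correct oxidation levels at C1 and C3 from the start. The chosen plan is better on convergence and step count, and its aryne regiochemistry is better secured than the pyrone orientation.

Alternative 3: The cut is C3–N2. In the forward direction, the dioxazolone A7 loses CO2 on a pentamethylcyclopentadienyl iridium catalyst (trivalent iridium, from [Cp*IrCl2]2 and AgNTf2), and the acyl nitrenoid inserts into the C3–H bond with retention to give the N-unsubstituted lactam A6.
- In its favour: the configuration is transferred and not created in the ring-forming event, by a stereospecific insertion that does not depend on an ion pair. On reliability of that one bond formation it is the equal or the better of the chosen plan.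
- Against it here: A7 must be enantiopure at a doubly benzylic, α-aryloxy C–H carbon, whose asymmetric synthesis is a problem as large as the original and which can racemize under acid, base or oxidants. So activated a C–H bond may react by stepwise hydride or hydrogen-atom abstraction, which would forfeit retention. Without a tailored chelating ligand, acyl nitrenoids tend towards Curtius rearrangement, and the electron-rich ring D offers competing arene amidation. A6 still needs N-alkylation next to a quaternary centre (N against O alkylation) and desilylation.
- Comparison: the stereochemical problem is moved, not removed, and the route is longer. The chosen plan creates C3 and the whole skeleton in one step and addresses the configuration at the last possible stage.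

Key step: step 10

Remarks on the chemistry.
- By fused-ring nomenclature the peri-lactone 11 is 3-(allyloxy)-7-methyl-2H-naphtho[1,8-bc]furan-2-one; the locants "7-allyloxy-4-methyl" do not fit its structure, which is otherwise unchanged.
- The naphthol is built from 4-hydroxyphenylacetone so that the C3' methyl is present from the start and no ester has to be reduced to a methyl group.
- The enantiomer of the phosphoric acid that furnishes the (S)-lactam is the one used in step 12. The sense of induction cannot be derived from a close precedent and is to be established on the first run.

## Steps

Step 1
Reactants: 1 4-hydroxyphenylacetone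
Product: 2 1-[4-(allyloxy)phenyl]propan-2-one
Conditions: allyl bromide, K2CO3, acetone, reflux
Reagents that add atoms: allyl bromide, C=CCBr
Why: Williamson ether synthesis; the phenoxide formed by K2CO3 is alkylated on oxygen much faster than the ketone is enolized under these conditions.

Step 2
Reactants: 2 1-[4-(allyloxy)phenyl]propan-2-one; 3 triethyl phosphonoacetate
Product: 5 4-[4-(allyloxy)phenyl]-3-methylbut-2-enoic acid (mixture of alkene isomers), via ethyl ester 4 (not isolated)
Conditions: NaH, THF, 0 °C to rt; then aq. NaOH, EtOH, 60 °C; HCl work-up
Reagents that add atoms: sodium hydroxide (aqueous), [Na+].[OH-]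
Why: Horner–Wadsworth–Emmons olefination followed by saponification in the same flask, with acid–base extraction removing phosphate and neutral material. Geometry and position of the double bond need no control because step 3 equilibrates them.

Step 3
Reactants: 5 4-[4-(allyloxy)phenyl]-3-methylbut-2-enoic acid
Product: 7 7-(allyloxy)-3-methylnaphthalen-1-ol, via naphthyl acetate 6 (not isolated)
Conditions: Ac2O, NaOAc, 130 °C; evaporation; then K2CO3 (cat.), MeOH, rt
Reagents that add atoms: none
Why: Stobbe-type benzannulation: acetate-mediated enolization of the mixed anhydride interconverts the alkene isomers and gives a dienyl ketene that closes C1'–C8a' ortho to the side chain (6π electrocyclization, formally a Friedel–Crafts acylation), and the naphthol is trapped as its acetate. Mild methanolysis then frees the naphthol; the allyl aryl ether should stay below the temperature range of its Claisen rearrangement for the short heating period.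

Step 4
Reactants: 7 7-(allyloxy)-3-methylnaphthalen-1-ol
Product: 8 tert-butyl 7-(allyloxy)-3-methylnaphthalen-1-yl carbonate
Conditions: Boc2O, DMAP (cat.), MeCN, rt
Reagents that add atoms: di-tert-butyl dicarbonate, CC(C)(C)OC(=O)OC(=O)OC(C)(C)C
Why: DMAP-catalysed O-acylation of a phenol; the carbonate damps the reactivity of ring E towards electrophiles and stores the carbon that becomes C3.

Step 5
Reactants: 8 tert-butyl 7-(allyloxy)-3-methylnaphthalen-1-yl carbonate
Product: 9 8-bromo-7-(allyloxy)-3-methylnaphthalen-1-yl tert-butyl carbonate
Conditions: NBS, MeCN, 0 °C to rt, dark
Reagents that add atoms: N-bromosuccinimide, O=C1CCC(=O)N1Br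
Why: Electrophilic aromatic bromination; C8' is the α position ortho to the C7' ether (the 1-position of a 2-alkoxynaphthalene) and is far more activated than any site of the carbonate-bearing ring. Polar conditions without light favour the arene over the allyl double bond.

Step 6
Reactants: 9 8-bromo-7-(allyloxy)-3-methylnaphthalen-1-yl tert-butyl carbonate
Product: 11 3-(allyloxy)-7-methyl-2H-naphtho[1,8-bc]furan-2-one, via tert-butyl hydroxynaphthoate 10 (not isolated)
Conditions: n-BuLi, THF, −78 °C; then CF3CO2H, CH2Cl2, rt
Reagents that add atoms: none
Why: Bromine–lithium exchange gives the peri aryllithium, which takes the carbonate carbonyl through a five-membered transition state (anionic Fries-type acyl transfer, Parham-type cyclization) and releases the naphtholate of 10. Acid then cleaves the tert-butyl ester and closes the peri-lactone, which forms readily from an 8-hydroxy-1-naphthoic acid.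

Step 7
Reactants: 12 ethanolamine
Product: 13 N-(2-hydroxyethyl)formamide
Conditions: HCO2Et, EtOH, 0 °C to rt
Reagents that add atoms: ethyl formate, CCOC=O
Why: Aminolysis of a formate ester; the amine is much more nucleophilic than the hydroxyl, so only nitrogen is formylated.

Step 8
Reactants: 13 N-(2-hydroxyethyl)formamide
Product: 14 N-[2-(tert-butyldiphenylsilyloxy)ethyl]formamide
Conditions: TBDPSCl, imidazole, CH2Cl2, rt
Reagents that add atoms: tert-butyldiphenylsilyl chloride, CC(C)(C)[Si](Cl)(c1ccccc1)c1ccccc1
Why: Standard imidazole-mediated silylation of a primary alcohol; the formamide N–H is not silylated under these conditions.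

Step 9
Reactants: 14 N-[2-(tert-butyldiphenylsilyloxy)ethyl]formamide
Product: 15 2-(tert-butyldiphenylsilyloxy)ethyl isocyanide
Conditions: POCl3, Et3N, CH2Cl2, −30 to 0 °C; aq. Na2CO3 quench
Reagents that add atoms: none
Why: Dehydration of an N-monosubstituted formamide to the isocyanide; the cold, basic medium leaves the silyl ether untouched.

Step 10
Reactants: 11 3-(allyloxy)-7-methyl-2H-naphtho[1,8-bc]furan-2-one; 15 2-(tert-butyldiphenylsilyloxy)ethyl isocyanide; 16 3-methoxy-2-(trimethylsilyl)phenyl trifluoromethanesulfonate
Product: 18 racemic spiro imino-isobenzofuran ketal (C7' allyl ether), via 3-methoxybenzyne 17 (not isolated)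
Conditions: CsF, MeCN, rt (16 added slowly; 15 and 16 in excess over 11)
Reagents that add atoms: none
Why: Fluoride attacks silicon in 16 and triflate leaves, releasing 17 in low stationary concentration. The isocyanide carbon of 15 adds to the aryne carbon remote from methoxy, because the aryl anion then sits next to the inductively withdrawing C–O bond; this puts the future C1 on C7a and the anion on C3a. The anion adds to the carbonyl of 11, an aryl ester made more electrophilic by the strain of the peri ring, and the tetrahedral alkoxide attacks the nitrilium carbon, closing the five-membered imino-isobenzofuran ring by 5-exo-dig. Opening of the tetrahedral alkoxide to a keto naphtholate is reversible, and capture by the nitrilium is the only productive exit, so both forms should converge on 18. The closest known reaction type is the aryne–isocyanide–carbonyl three-component coupling to imino-isobenzofurans, in which aryl esters are established third components; 11 is a cyclic aryl ester, so a spiro ketal results in place of an aryloxy ketal. C3 becomes stereogenic without control, which is of no consequence because step 12 ionizes it again. The step needs the regiochemistry of aryne attack, which the methoxy group secures, and addition of the isocyanide before the carbonyl partner, which its higher nucleophilicity towards arynes secures; the silyl ether and the allyl ether are inert to CsF in MeCN.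

Step 11
Reactants: 18 racemic spiro imino-isobenzofuran ketal (C7' allyl ether)
Product: 19 racemic spiro imino-isobenzofuran ketal with free C7' hydroxyl
Conditions: Pd(PPh3)4 (cat.), PhNHMe, THF, rt
Reagents that add atoms: none
Why: Tsuji–Trost-type deallylation: zerovalent palladium ionizes the aryl allyl ether and N-methylaniline captures the π-allyl complex. The medium is neither acidic nor strongly basic, so the imidate ketal should not ionize before the chiral acid is present.

Step 12
Reactants: 19 racemic spiro imino-isobenzofuran ketal with free C7' hydroxyl
Product: 20 (S)-spiro lactam silyl ether
Conditions: 3,3'-bis(2,4,6-triisopropylphenyl)-1,1'-binaphthyl-2,2'-diyl hydrogen phosphate (10 mol %, whichever enantiomer leads to (S)-20), 5 Å molecular sieves, toluene, −40 °C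
Reagents that add atoms: none
Why: Proposed new method: the acid protonates the imidate nitrogen and the C3–O bond ionizes with help from O1' and the free C7' hydroxyl, giving an oxocarbenium ion with ortho-quinone methide character that stays hydrogen-bonded to the chiral phosphate together with the released amide N–H. The nitrogen then closes ring B (5-exo-trig) on one face of C3, the two faces corresponding to the two rotamers about C3–C3a that the phosphate pocket distinguishes, and the product, a more stable and much less basic amide, should not re-ionize readily. The closest known reaction types are the acid-mediated isomerization of imino-isobenzofurans to isoindolinones and the chiral phosphoric acid-catalysed addition of N–H nucleophiles to ortho-quinone methides and N-acyl ketiminium ions.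

Step 13
Reactants: 20 (S)-spiro lactam silyl ether
Product: 21 (S)-spiro lactam diol (target)
Conditions: Bu4NF, AcOH, THF, 0 °C to rt
Reagents that add atoms: none
Why: Fluoride cleavage of the silyl ether; acetic acid keeps the medium from becoming basic enough to form the C7' naphtholate, which could open the N,O-ketal through a quinone methide and scramble C3.

## Compound list

1 | 4-hydroxyphenylacetone, 1-(4-hydroxyphenyl)propan-2-one | CC(=O)Cc1ccc(O)cc1 | starting material
2 | 1-[4-(allyloxy)phenyl]propan-2-one | C=CCOc1ccc(CC(C)=O)cc1 | intermediate
3 | triethyl phosphonoacetate | CCOC(=O)CP(=O)(OCC)OCC | starting material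
4 | ethyl 4-[4-(allyloxy)phenyl]-3-methylbut-2-enoate (alkene isomers; formed in the flask) | C=CCOc1ccc(CC(C)=CC(=O)OCC)cc1 | intermediate
5 | 4-[4-(allyloxy)phenyl]-3-methylbut-2-enoic acid (alkene isomers) | C=CCOc1ccc(CC(C)=CC(=O)O)cc1 | intermediate
6 | 7-(allyloxy)-3-methylnaphthalen-1-yl acetate (formed in the flask) | CC(=O)Oc1cc(C)cc2ccc(OCC=C)cc12 | intermediate
7 | 7-(allyloxy)-3-methylnaphthalen-1-ol | Oc1cc(C)cc2ccc(OCC=C)cc12 | intermediate
8 | tert-butyl 7-(allyloxy)-3-methylnaphthalen-1-yl carbonate | CC(C)(C)OC(=O)Oc1cc(C)cc2ccc(OCC=C)cc12 | intermediate
9 | 8-bromo-7-(allyloxy)-3-methylnaphthalen-1-yl tert-butyl carbonate | CC(C)(C)OC(=O)Oc1cc(C)cc2ccc(OCC=C)c(Br)c12 | intermediate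
10 | tert-butyl 2-(allyloxy)-8-hydroxy-6-methyl-1-naphthoate (formed in the flask as its lithium naphtholate) | CC(C)(C)OC(=O)c1c(OCC=C)ccc2cc(C)cc(O)c12 | intermediate
11 | 3-(allyloxy)-7-methyl-2H-naphtho[1,8-bc]furan-2-one | C=CCOc1ccc2cc(C)cc3OC(=O)c1c23 | intermediate
12 | ethanolamine | NCCO | starting material
13 | N-(2-hydroxyethyl)formamide | O=CNCCO | intermediate
14 | N-[2-(tert-butyldiphenylsilyloxy)ethyl]formamide | O=CNCCO[Si](c1ccccc1)(c1ccccc1)C(C)(C)C | intermediate
15 | 2-(tert-butyldiphenylsilyloxy)ethyl isocyanide | [C-]#[N+]CCO[Si](c1ccccc1)(c1ccccc1)C(C)(C)C | intermediate
16 | 3-methoxy-2-(trimethylsilyl)phenyl trifluoromethanesulfonate | COc1cccc(OS(=O)(=O)C(F)(F)F)c1[Si](C)(C)C | starting material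
17 | 3-methoxybenzyne (formed in the flask) | COC1=CC=CC#C1 | intermediate
18 | racemic spiro ketal: 3-{[2-(tert-butyldiphenylsilyloxy)ethyl]imino}-7-methoxy-1,3-dihydroisobenzofuran whose C1 is also C2 of a 3-(allyloxy)-7-methyl-2H-naphtho[1,8-bc]furan | COc1cccc2c1C1(Oc3cc(C)cc4ccc(OCC=C)c1c34)OC2=NCCO[Si](c1ccccc1)(c1ccccc1)C(C)(C)C | intermediate
19 | racemic spiro ketal: as 18, with 3-hydroxy in place of 3-(allyloxy) on the naphthofuran | COc1cccc2c1C1(Oc3cc(C)cc4ccc(O)c1c34)OC2=NCCO[Si](c1ccccc1)(c1ccccc1)C(C)(C)C | intermediate
20 | (S)-spiro lactam silyl ether: 2-[2-(tert-butyldiphenylsilyloxy)ethyl]-4-methoxyisoindolin-1-one whose C3 is also C2 of a 3-hydroxy-7-methyl-2H-naphtho[1,8-bc]furan | COc1cccc2c1[C@]1(Oc3cc(C)cc4ccc(O)c1c34)N(CCO[Si](c1ccccc1)(c1ccccc1)C(C)(C)C)C2=O | intermediate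
21 | (S)-spiro lactam diol: 2-(2-hydroxyethyl)-4-methoxyisoindolin-1-one whose C3 is also C2 of a 3-hydroxy-7-methyl-2H-naphtho[1,8-bc]furan | COc1cccc2c1[C@]1(Oc3cc(C)cc4ccc(O)c1c34)N(CCO)C2=O | target

## Step count and least certain steps

Total step count: 13. Longest linear sequence: 10 steps (steps 1 to 6, then 10 to 13); the isocyanide branch (steps 7 to 9) has 3 steps.

Step 12 (the one step beyond known chemistry). What may go wrong:
- loss of enantiomeric purity, through a poorly differentiated ion pair, through an uncatalysed or achiral-acid background transposition, or through re-ionization of the product;
- interception of the cation by traces of water, which would open the ketal to a keto amide.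

Fallback, by known chemistry: it sets out from 19. A catalytic amount of an achiral acid (diphenyl hydrogen phosphate, CH2Cl2, rt) should bring about the same oxygen-to-nitrogen transposition without stereocontrol and give the racemic lactam silyl ether F1. Preparative chromatography on a chiral stationary phase then separates the enantiomers and delivers 20, where the route is rejoined. The unwanted enantiomer can be returned to the racemate by renewed acid treatment and recycled.

Step 10 (key step). What may go wrong:
- protonation of the methoxy-flanked aryl anion, or its capture by a second aryne, before it reaches the hindered lactone carbonyl;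
- irreversible diversion of the ring-opened keto naphtholate (O-arylation by the aryne);
- slow loss of the silyl ether to fluoride.

Fallback: it sets out from 11 and 12 and replaces the three-component coupling by a two-component organolithium addition.
- 12 is O-silylated (TBDPSCl, imidazole) to 2-(tert-butyldiphenylsilyloxy)ethanamine F2.
- F2 is acylated with 3-methoxybenzoyl chloride (Et3N) to N-[2-(tert-butyldiphenylsilyloxy)ethyl]-3-methoxybenzamide F3.
- Double deprotonation (s-BuLi, TMEDA, THF, −78 °C) lithiates the carbon between the amide and the methoxy group (directed ortho metalation), and the aryllithium adds to 11.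
- Acid work-up (p-TsOH, CH2Cl2) closes the hydroxy lactam onto the liberated C1' naphthol and gives the racemic C7' allyl ether lactam F4.
- Deallylation as in step 11 gives the racemic lactam silyl ether F1, which is resolved as described for step 12 and comes back to the route at 20.

Step 11. What may go wrong: premature, uncatalysed oxygen-to-nitrogen transposition once the naphthol is unmasked (the free hydroxyl assists ionization of the ketal), which would feed racemic lactam into step 12; aminolysis of the imidate is a lesser risk.

Fallback: it sets out from 18 and inverts the order. The chiral acid of step 12, in the appropriate hand, is applied to 18 itself, before unmasking, to give the C7' allyl ether lactam F5 (spiro carbon as in 20), in which the phosphate is held by the amide N–H alone. Zerovalent palladium deallylation of F5, which no longer contains an imidate, then gives 20.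

Step 6. What may go wrong: attack of n-BuLi on the carbonate carbonyl in competition with bromine–lithium exchange, or carbolithiation of the neighbouring allyl ether by the aryllithium if the acyl transfer is slow.

Fallback: it sets out from 9 and replaces the intramolecular acyl transfer by external carboxylation. CF3CO2H removes the carbonate to give 8-bromo-7-(allyloxy)-3-methylnaphthalen-1-ol F6. Deprotonation with NaH, bromine–lithium exchange (n-BuLi, THF, −78 °C), quenching with CO2 and acidification should give the 8-hydroxy-1-naphthoic acid, which lactonizes to 11.

## Further compounds

F1 | step 12 | racemic spiro lactam silyl ether (racemate of 20) | COc1cccc2c1C1(Oc3cc(C)cc4ccc(O)c1c34)N(CCO[Si](c1ccccc1)(c1ccccc1)C(C)(C)C)C2=O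
F2 | step 10 | 2-(tert-butyldiphenylsilyloxy)ethanamine | NCCO[Si](c1ccccc1)(c1ccccc1)C(C)(C)C
F3 | step 10 | N-[2-(tert-butyldiphenylsilyloxy)ethyl]-3-methoxybenzamide | COc1cccc(c1)C(=O)NCCO[Si](c1ccccc1)(c1ccccc1)C(C)(C)C
F4 | step 10 | racemic C7' allyl ether of the spiro lactam silyl ether | COc1cccc2c1C1(Oc3cc(C)cc4ccc(OCC=C)c1c34)N(CCO[Si](c1ccccc1)(c1ccccc1)C(C)(C)C)C2=O
F5 | step 11 | C7' allyl ether of the spiro lactam silyl ether, spiro carbon arranged as in 20 | COc1cccc2c1[C@]1(Oc3cc(C)cc4ccc(OCC=C)c1c34)N(CCO[Si](c1ccccc1)(c1ccccc1)C(C)(C)C)C2=O
F6 | step 6 | 8-bromo-7-(allyloxy)-3-methylnaphthalen-1-ol | Oc1cc(C)cc2ccc(OCC=C)c(Br)c12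
A1 | alternative 1 | (2-bromo-6-methoxyphenyl)(2-hydroxy-6-methyl-8-triisopropylsilyloxynaphthalen-1-yl)methanone | COc1cccc(Br)c1C(=O)c1c(O)ccc2cc(C)cc(O[Si](C(C)C)(C(C)C)C(C)C)c12
A2 | alternative 1 | 1-(2-bromo-6-methoxyphenyl)-2-diazo-3-[4-methyl-2-(triisopropylsilyloxy)-6-vinylphenyl]propane-1,3-dione | COc1cccc(Br)c1C(=O)C(=[N+]=[N-])C(=O)c1c(C=C)cc(C)cc1O[Si](C(C)C)(C(C)C)C(C)C
A3 | alternative 2 | methyl 2-{[2,8-bis(benzyloxy)-6-methylnaphthalen-1-yl]carbonyl}-3-methoxybenzoate | COC(=O)c1cccc(OC)c1C(=O)c1c(OCc2ccccc2)ccc2cc(C)cc(OCc3ccccc3)c12
A4 | alternative 2 | 3-methoxy-2H-pyran-2-one | COC1=CC=COC1=O
A5 | alternative 2 | methyl 4-[2,8-bis(benzyloxy)-6-methylnaphthalen-1-yl]-4-oxobut-2-ynoate | COC(=O)C#CC(=O)c1c(OCc2ccccc2)ccc2cc(C)cc(OCc3ccccc3)c12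
A6 | alternative 3 | N-unsubstituted spiro lactam with the C7' hydroxyl as triisopropylsilyl ether, spiro carbon arranged as in the target | COc1cccc2c1[C@]1(Oc3cc(C)cc4ccc(O[Si](C(C)C)(C(C)C)C(C)C)c1c34)NC2=O
A7 | alternative 3 | 3-aryl-1,4,2-dioxazol-5-one whose aryl group is 3-methoxyphenyl carrying at C2 the 7-methyl-3-(triisopropylsilyloxy)-2H-naphtho[1,8-bc]furan-2-yl group, single enantiomer at the C–H carbon | COc1cccc(C2=NOC(=O)O2)c1[C@H]1Oc2cc(C)cc3ccc(O[Si](C(C)C)(C(C)C)C(C)C)c1c23
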